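## Structural features

The target is a trans-α,β-dibenzyl-γ-butyrolactone (Cα R, Cβ R) whose two benzyl groups are 5-substituted guaiacyl rings. The Cα arm is ring B, which carries, on the carbon ortho to its free phenol, the open chain C7(OH)(ring A)–C8(H)–C9H2OH with C7 S and C8 S, so that 7-OH and ring B are anti when ring A–C7–C8–C9 is drawn extended. The Cβ arm is the ring-closed counterpart of that unit, a trans-(2S,3R)-2-(4-hydroxy-3-methoxyphenyl)-3-hydroxymethyl-7-methoxy-2,3-dihydrobenzofuran joined through C5. The six stereocentres form three adjacent pairs (C7/C8, Cα/Cβ, C2/C3) that are remote from one another, so each pair must be set in absolute terms. The fragile sites are the p-hydroxybenzylic C7–OH (under acid it ionises and the neighbouring ring B phenol would trap it as a second coumaran; like the benzylic C2–O bond it can also be hydrogenolysed), the epimerisable Cα and three oxidisable phenols. The real difficulty is the pair of benzylic centres C8 and C3, each a CH with a hydroxymethyl arm and a carbinol arm on a crowded arene carbon, and then C7, which must be set relative to C8 in an open chain. The key step exploits the fact that the ring B carbon bearing C8 is ortho to the phenol oxygen, while the other ortho carbon bears OMe and the para carbon bears the chain to the lactone (bromine as placeholder), so an allyl group on that oxygen can move to this carbon only. C8 and C3 carry the same set of substituents in opposite sense, so one rearrangement product can supply both halves if the roles of its two arms are exchanged.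

## Logic of the disconnections

43 ⇒ 42 ⇒ 41. The cuts are three aryl O–benzyl bonds and, before them, three O–silyl bonds. They come last because the free phenols and the free C7 carbinol tolerate neither acid, base nor organometallic reagents. The skeleton is unchanged, but all six acidic hydroxyls disappear. The forward steps must avoid acid altogether, so the silyl ethers go first under buffered fluoride and the benzyl ethers last under neutral hydrogen.

41 ⇒ 39 + 20. The bond cut is Cα–CH2 of the ring B arm. The enolate of a β-substituted butyrolactone is alkylated anti to the β-substituent, so this cut reduces the Cα/Cβ pair to the single centre Cβ and divides the molecule into two halves of similar size. The forward step demands a benzylic bromide without acidic protons (hence the silyl ether at C7 in 20) and complete, cold enolisation of 39.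

39 ⇒ 38 ⇒ 29 + 35, and 35 ⇒ 30 + 31. The bonds cut are C–CO2Et and aryl–CH2 of the benzofuran arm. The cyclopropane methylene of 35 is an electrophilic CH2 on a carbon that already has the Cβ configuration, so 29 is used as it is, without one-carbon homologation, and Cβ is traced to 30. The forward steps demand clean halogen–metal exchange on 29, copper-directed attack at the cyclopropane and not at a carbonyl group, and a dealkoxycarbonylation that spares silyl and benzyl ethers. In the formation of 35 the malonate must open the epoxide before chloride is displaced, or the enantiomer forms.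

29 ⇒ 27 (through 28) ⇒ 26 + 14. The bonds cut are O1–C2 and then C2–aryl. A benzylic carbinol ortho to a phenol closes readily to the five-membered ether, and the trans ring is the stable one, so C2 needs no control of its own and follows from C3. The coumaran is thereby reduced to an α-aryl aldehyde and an aryl Grignard reagent. The forward steps demand a phenol protecting group that falls under the ring-closing acid, a silyl ether that does not, and an aryl donor that does not enolise 26.

26 ⇒ 25 ⇒ 24 ⇒ 23 ⇒ 21 ⇒ 9. Only the propenyl C=C bond is cut; what changes is the role of the two arms at the stereocentre. In 12 the propenyl arm becomes the formyl group. In 26 it becomes the protected hydroxymethyl arm and the original silyloxymethyl arm becomes the formyl group. This exchange reverses the sense of the centre, so the same 9 that delivers C8 also delivers C3, and one chiral intermediate serves both halves. The demand is that 23, a 1,3-diol silylated on one arm only, never meets conditions that let silicon migrate between the two oxygens.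

20 ⇒ 19 ⇒ 16 ⇒ 15 ⇒ 12 + 14. The bonds cut are C–Br, aryl–CH2OH (back to the aryl bromide), O–Si at C7 and the C7–ring A bond. The last cut leaves 12, whose only stereocentre is C8, and addition anti to ring B should then set C7. The demands are high facial selectivity, no α-deprotonation of 12, and a bromine–lithium exchange on 16 that outruns any deprotonation.

12 ⇒ 10 ⇒ 9. The propenyl C=C bond (a latent formyl group) and the O–benzyl bond are cut. The phenol must be masked before ozone is used, and the mask must later leave without acid.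

9 ⇒ 7 (through 8). The C8–aryl bond is cut and replaced by the aryl–O–CH(CH3) ether bond. A hindered benzylic C–C stereocentre is exchanged for a C–O stereocentre two atoms away that comes from the chiral pool, and the arene is simplified to 1. The forward step must be concerted and suprafacial, must start from a geometrically pure E alkene, and has only one ortho carbon to go to.

7 ⇒ 6 ⇒ 5 ⇒ 3 (through 4) ⇒ 1 + 2, and 14 ⇒ 13 ⇒ 1. The cuts are O–Si, the C=C bond (olefination of 4), the aryl O–C bond, and for 14 the C–Mg bond and then an O–benzyl bond. The ether bond is made on 2 itself, where SN2 inversion is clean and no allylic system offers an SN2′ path, and the chain is then grown by two carbons. The demand is that 4 is not epimerised, so it is made and consumed in one flask. The aryl donor 14 serves both halves and is made once.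

## Other disconnections considered

Alternative 1: The cut is the C2–C3 bond of the dihydrobenzofuran. In the forward direction the aryl diazoacetate A1, whose phenol oxygen carries the 4-benzyloxy-3-methoxybenzyl group, would be decomposed by Rh2(R-PTTL)4 (or its antipode, should the sense prove opposite). The rhodium carbenoid would insert into the benzylic O–CH2 C–H bond, close the furan ring and give the cis ester A2. NaOMe would then epimerise C3 to the trans ester A3, and reduction of the ester group would give the hydroxymethyl arm.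
- Note on descriptors: the trans ester A3 is (2S,3S), because CO2Me outranks C2 at C3. (2S,3R) is the descriptor of the cis ester A2, and of the trans series only after the ester has become CH2OH.
- In its favour: both ring stereocentres come from a catalyst, no stoichiometric chiral material is consumed, and a 5-bromo coumaran of the type of 29 should be reached in fewer steps than by steps 14 to 20. On step economy for this half it is the better plan.
- Against it here: it solves only the ring-closed half, so C8 and C7 would need a second, unrelated method, whereas 9 serves both halves. The ether oxygen next to the carbenoid can form an oxonium ylide, and the electron-rich benzyl ring can be cyclopropanated, both in competition with insertion. The epimerisation passes through an ester enolate that can expel the C2 phenoxide, a ring opening that would erase C2.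
- Comparison: catalyst control in a reactive intermediate stands against a stereospecific shift whose outcome is fixed by substrate geometry. In the level of enantiocontrol to be expected the two are equal.

Alternative 2: The cut is the C7–C8 bond of the open unit. In the forward direction the ring B arylacetyl oxazolidinone A4 and O-benzylvanillin A5 would be combined with MgCl2, triethylamine and chlorotrimethylsilane to give, after desilylation, the anti-aldol imide A6. This creates C7 and C8 together without closing a ring, and reductive removal of the auxiliary would give the 1,3-diol.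
- In its favour: C7 is fixed by the auxiliary and a closed transition state, not by the Felkin–Anh bias on which step 10 relies. On control of C7 it is the better plan. It is convergent and uses a non-enolisable aldehyde, the kind this reaction needs.
- Against it here: A4 needs a one-carbon side chain ortho to the phenol oxygen of 1, which costs several steps that the rearrangement saves. Its enolate is a hindered aryl acetate flanked by an ortho benzyloxy group. A6 is an α-aryl-β-hydroxy imide that can revert by retro-aldol cleavage or epimerise at C8 while the auxiliary is removed. The benzofuran half would need the antipodal auxiliary or another method.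
- Comparison: in step count for the ring B half the two plans are about equal. The chosen plan is more economical overall because one chiral intermediate feeds both halves.

Alternative 3: The cut is the bond between Cβ and the CH2 group of the benzofuran arm. In the forward direction the lithium enolate of the chiral-pool lactone A7 would be alkylated by the benzylic bromide A8 on the face opposite to the trityloxymethyl group to give A9. Its new centre becomes Cβ once the lactone is transposed (reduction to the triol, detritylation, glycol cleavage, oxidation) to a lactone of the type of 39.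
- In its favour: the 1,3-induction of this enolate alkylation is highly predictable. In stereochemical reliability it is the equal of steps 21 to 23.
- Against it here: it needs A8, three steps beyond an aryl bromide such as 29, and four more steps for the transposition, some with LiAlH4 and acid on a compound that holds a benzylic ether and a silyl ether. Steps 22 and 23 reach 39 in two steps from 29. It does nothing for C7, C8, C2 or C3.
- Comparison: it could replace steps 21 to 23 but not the key step, and on step economy the chosen sequence is the better.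

Key step: step 5

Remark: TBS = tert-butyldimethylsilyl, TBDPS = tert-butyldiphenylsilyl, Bn = benzyl, MOM = methoxymethyl. Compounds 13 and 35 are assumed to be prepared (steps 8 and 21) although both can be bought, so the step count is the conservative one. The Grignard reagent 14 is assumed to be made once, kept under argon as a THF solution and titrated before each of its two uses (steps 10 and 19).

## Route

Step 1
Reactants: 1 4-bromo-2-methoxyphenol; 2 ethyl (S)-lactate
Product: 3 ethyl (2R)-2-(4-bromo-2-methoxyphenoxy)propanoate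
Conditions: PPh3, DIAD, THF, 0 °C → rt
Reagents that add atoms: none
Why: Mitsunobu reaction: the phenoxide displaces the activated lactate hydroxyl by SN2 with inversion, giving the (R)-aryl ether. The C–O bond is made here and not on a later allylic alcohol because the α-ester favours clean SN2 and there is no allylic system to divert the attack.

Step 2
Reactants: 3 ethyl (2R)-2-(4-bromo-2-methoxyphenoxy)propanoate
Product: 5 ethyl (2E,4R)-4-(4-bromo-2-methoxyphenoxy)pent-2-enoate, via aldehyde 4 (not isolated)
Conditions: i-Bu2AlH, CH2Cl2, −78 °C; then NaH, (EtO)2P(O)CH2CO2Et, THF, −78 °C → rt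
Reagents that add atoms: triethyl phosphonoacetate, CCOC(=O)CP(=O)(OCC)OCC
Why: Partial ester reduction stops at the aluminium hemiacetal, and the aldehyde released in the presence of the phosphonate anion is trapped at once (Horner–Wadsworth–Emmons olefination), so the epimerisable α-aryloxy aldehyde is never handled. The E enoate should dominate, and any Z isomer is removed here by chromatography so that the later chirality transfer starts from geometrically pure material.

Step 3
Reactants: 5 ethyl (2E,4R)-4-(4-bromo-2-methoxyphenoxy)pent-2-enoate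
Product: 6 (2E,4R)-4-(4-bromo-2-methoxyphenoxy)pent-2-en-1-ol
Conditions: i-Bu2AlH (2.2 equiv), CH2Cl2, −78 → 0 °C
Reagents that add atoms: none
Why: 1,2-Reduction of the unsaturated ester by i-Bu2AlH gives the E allylic alcohol and should leave the aryl bromide, the aryl ether and the double bond untouched.

Step 4
Reactants: 6 (2E,4R)-4-(4-bromo-2-methoxyphenoxy)pent-2-en-1-ol
Product: 7 (2E,4R)-4-(4-bromo-2-methoxyphenoxy)-1-(TBSO)pent-2-ene
Conditions: TBSCl, imidazole, CH2Cl2, 0 °C → rt
Reagents that add atoms: tert-butyl(chloro)dimethylsilane, CC(C)(C)[Si](C)(C)Cl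
Why: Standard silylation of a primary alcohol. The silyl ether is inert to Eu(fod)3, and a silyloxymethyl terminus does not stabilise an allyl cation, which keeps the next step concerted.

Step 5
Reactants: 7 (2E,4R)-4-(4-bromo-2-methoxyphenoxy)-1-(TBSO)pent-2-ene
Product: 9 4-bromo-2-[(2S,3E)-1-(TBSO)pent-3-en-2-yl]-6-methoxyphenol, via dienone 8 (not isolated)
Conditions: Eu(fod)3 (10 mol %), CHCl3, 55 °C
Reagents that add atoms: none
Why: Eu(fod)3 binds the guaiacyl O,O-pair of 7 and lowers the barrier of a concerted, suprafacial [3,3] shift of the allyl unit from oxygen to the only unsubstituted ortho carbon through a chair transition state, giving dienone 8, which tautomerises to phenol 9. The closest known reaction type is the aromatic Claisen rearrangement of enantioenriched secondary allyl aryl ethers with 1,3-chirality transfer, run thermally or with Eu(fod)3. No ring is closed. The new stereocentre C8 is controlled by the ether carbinol centre: with the methyl group pseudo-equatorial and the E double bond, the aryl carbon is delivered to the face of the alkene terminus on the side that the oxygen leaves, so (R,E)-7 should give (S)-9 with an E-propenyl group. The step needs site selectivity, which the methoxy group on the second ortho carbon and the bromine on the para carbon secure, because attack at the methoxy-bearing carbon is reversible and unproductive. It needs complete chirality transfer, which the E geometry purified at 5 and the non-stabilising silyloxymethyl terminus secure by disfavouring ionisation. It needs a mild temperature so that 9 does not add its phenol to the propenyl group, which the catalyst provides.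

Step 6
Reactants: 9 4-bromo-2-[(2S,3E)-1-(TBSO)pent-3-en-2-yl]-6-methoxyphenol
Product: 10 2-(benzyloxy)-5-bromo-1-[(2S,3E)-1-(TBSO)pent-3-en-2-yl]-3-methoxybenzene
Conditions: BnBr, K2CO3, DMF, rt
Reagents that add atoms: benzyl bromide, BrCc1ccccc1
Why: Williamson etherification of the phenoxide. The benzyl ether withstands ozone, organometallic reagents and fluoride, and leaves at the end under neutral hydrogen, which the acid-sensitive C7 carbinol requires.

Step 7
Reactants: 10 2-(benzyloxy)-5-bromo-1-[(2S,3E)-1-(TBSO)pent-3-en-2-yl]-3-methoxybenzene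
Product: 12 (2S)-2-[2-(benzyloxy)-5-bromo-3-methoxyphenyl]-3-(TBSO)propanal, via ozonide 11 (not isolated)
Conditions: O3, CH2Cl2, −78 °C (Sudan red 7B end point); PPh3, −78 °C → rt
Reagents that add atoms: ozone, [O-][O+]=O
Why: Ozonolysis with reductive work-up: the alkene reacts far faster than the bromine-deactivated arene, and the phosphine reduces the ozonide under neutral conditions, so the α-aryl aldehyde should keep its configuration. It is used crude.

Step 8
Reactants: 1 4-bromo-2-methoxyphenol
Product: 13 1-(benzyloxy)-4-bromo-2-methoxybenzene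
Conditions: BnBr, K2CO3, acetone, reflux
Reagents that add atoms: benzyl bromide, BrCc1ccccc1
Why: Williamson etherification. The same phenol thus supplies the aryl donor for ring A and for the aryl group at C2 of the benzofuran.

Step 9
Reactants: 13 1-(benzyloxy)-4-bromo-2-methoxybenzene
Product: 14 [4-(benzyloxy)-3-methoxyphenyl]magnesium bromide (THF solution)
Conditions: Mg turnings (I2 crystal), THF, rt → 45 °C; kept under argon, titrated before use
Reagents that add atoms: magnesium, [Mg]
Why: Grignard reagent formation by insertion of magnesium into the aryl C–Br bond; the benzyl and methyl ethers are inert to the reagent. One solution serves both aryl additions (steps 10 and 19).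

Step 10
Reactants: 12 (2S)-2-[2-(benzyloxy)-5-bromo-3-methoxyphenyl]-3-(TBSO)propanal; 14 [4-(benzyloxy)-3-methoxyphenyl]magnesium bromide
Product: 15 (1S,2S)-1-[4-(benzyloxy)-3-methoxyphenyl]-2-[2-(benzyloxy)-5-bromo-3-methoxyphenyl]-3-(TBSO)propan-1-ol
Conditions: LaCl3·2LiCl, THF, −78 °C; then aq. NH4Cl
Reagents that add atoms: none
Why: Grignard addition under Felkin–Anh control: the bulky ring B lies anti to the incoming aryl group, which passes the small hydrogen, so the 7,8-anti (1S,2S) alcohol should prevail, and a chelate through the silyloxy oxygen would lead to the same face. LaCl3·2LiCl activates the carbonyl group and lowers the basicity of the reagent, which should suppress α-deprotonation; a minor syn epimer would be removed by chromatography.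

Step 11
Reactants: 15 (1S,2S)-1-[4-(benzyloxy)-3-methoxyphenyl]-2-[2-(benzyloxy)-5-bromo-3-methoxyphenyl]-3-(TBSO)propan-1-ol
Product: 16 (1S,2S)-1-[4-(benzyloxy)-3-methoxyphenyl]-2-[2-(benzyloxy)-5-bromo-3-methoxyphenyl]-1,3-bis(TBSO)propane
Conditions: TBSOTf, 2,6-lutidine, CH2Cl2, −78 → 0 °C
Reagents that add atoms: tert-butyldimethylsilyl trifluoromethanesulfonate, CC(C)(C)[Si](C)(C)OS(=O)(=O)C(F)(F)F
Why: Silylation of the secondary benzylic alcohol with the silyl triflate under lutidine buffering removes the last acidic proton before lithiation and enolate alkylation. Any silyl shift between O9 and O7 in step 10 would converge on the same product here.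

Step 12
Reactants: 16 (1S,2S)-1-[4-(benzyloxy)-3-methoxyphenyl]-2-[2-(benzyloxy)-5-bromo-3-methoxyphenyl]-1,3-bis(TBSO)propane
Product: 19 {4-(benzyloxy)-3-[(1S,2S)-1-[4-(benzyloxy)-3-methoxyphenyl]-1,3-bis(TBSO)propan-2-yl]-5-methoxyphenyl}methanol, via aryllithium 17 (not isolated), via aldehyde 18 (not isolated)
Conditions: n-BuLi, THF, −78 °C; DMF, −78 → 0 °C; then MeOH, NaBH4, 0 °C
Reagents that add atoms: N,N-dimethylformamide, CN(C)C=O
Why: Bromine–lithium exchange at −78 °C is faster than any deprotonation. Formylation of the aryllithium and NaBH4 reduction in the same flask should give the benzylic alcohol.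

Step 13
Reactants: 19 {4-(benzyloxy)-3-[(1S,2S)-1-[4-(benzyloxy)-3-methoxyphenyl]-1,3-bis(TBSO)propan-2-yl]-5-methoxyphenyl}methanol
Product: 20 2-(benzyloxy)-5-(bromomethyl)-1-[(1S,2S)-1-[4-(benzyloxy)-3-methoxyphenyl]-1,3-bis(TBSO)propan-2-yl]-3-methoxybenzene
Conditions: CBr4, PPh3, CH2Cl2, 0 °C
Reagents that add atoms: tetrabromomethane, BrC(Br)(Br)Br
Why: The Appel reaction converts the primary benzylic alcohol to the bromide under neutral conditions that spare both silyl ethers. The electron-rich benzyl bromide is used without storage.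

Step 14
Reactants: 9 4-bromo-2-[(2S,3E)-1-(TBSO)pent-3-en-2-yl]-6-methoxyphenol
Product: 21 5-bromo-1-[(2S,3E)-1-(TBSO)pent-3-en-2-yl]-3-methoxy-2-(methoxymethoxy)benzene
Conditions: MOMCl, i-Pr2NEt, CH2Cl2, 0 °C → rt
Reagents that add atoms: chloromethyl methyl ether, COCCl
Why: O-Alkylation of the second portion of the phenol gives an acetal that withstands ozone, periodinane and Grignard reagents but falls under the same acid that later closes the furan ring.

Step 15
Reactants: 21 5-bromo-1-[(2S,3E)-1-(TBSO)pent-3-en-2-yl]-3-methoxy-2-(methoxymethoxy)benzene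
Product: 23 (2R)-2-[5-bromo-3-methoxy-2-(methoxymethoxy)phenyl]-3-(TBSO)propan-1-ol, via ozonide 22 (not isolated)
Conditions: O3, CH2Cl2, −78 °C; then NaBH4, MeOH, −78 → 0 °C
Reagents that add atoms: ozone, [O-][O+]=O
Why: Ozonolysis with NaBH4 work-up trims the propenyl arm to a hydroxymethyl group, and cold reduction should outrun epimerisation of the transient aldehyde. The mild medium should not induce silyl migration between the two primary oxygens, which would exchange the arms and erode the configuration.

Step 16
Reactants: 23 (2R)-2-[5-bromo-3-methoxy-2-(methoxymethoxy)phenyl]-3-(TBSO)propan-1-ol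
Product: 24 (2S)-2-[5-bromo-3-methoxy-2-(methoxymethoxy)phenyl]-1-(TBSO)-3-(TBDPSO)propane
Conditions: TBDPSCl, imidazole, CH2Cl2, 0 °C → rt
Reagents that add atoms: tert-butyl(chloro)diphenylsilane, CC(C)(C)[Si](Cl)(c1ccccc1)c1ccccc1
Why: Silylation with the bulkier, more acid-stable silyl chloride differentiates the two arms permanently. The former propenyl arm is now the persistent CH2O arm.

Step 17
Reactants: 24 (2S)-2-[5-bromo-3-methoxy-2-(methoxymethoxy)phenyl]-1-(TBSO)-3-(TBDPSO)propane
Product: 25 (2S)-2-[5-bromo-3-methoxy-2-(methoxymethoxy)phenyl]-3-(TBDPSO)propan-1-ol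
Conditions: camphorsulfonic acid (10 mol %), MeOH/CH2Cl2, 0 °C
Reagents that add atoms: none
Why: Acid-catalysed methanolysis cleaves a primary TBS ether much faster than a TBDPS ether or an aryl MOM acetal at 0 °C. The arm set free is the one that was silylated in 9, so the sense of the stereocentre relative to 12 is reversed.

Step 18
Reactants: 25 (2S)-2-[5-bromo-3-methoxy-2-(methoxymethoxy)phenyl]-3-(TBDPSO)propan-1-ol
Product: 26 (2R)-2-[5-bromo-3-methoxy-2-(methoxymethoxy)phenyl]-3-(TBDPSO)propanal
Conditions: Dess–Martin periodinane, NaHCO3, CH2Cl2, 0 °C → rt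
Reagents that add atoms: none
Why: Dess–Martin oxidation under bicarbonate buffering gives the α-aryl aldehyde without base or heat. It is used at once.

Step 19
Reactants: 26 (2R)-2-[5-bromo-3-methoxy-2-(methoxymethoxy)phenyl]-3-(TBDPSO)propanal; 14 [4-(benzyloxy)-3-methoxyphenyl]magnesium bromide
Product: 27 (1R,2R)-1-[4-(benzyloxy)-3-methoxyphenyl]-2-[5-bromo-3-methoxy-2-(methoxymethoxy)phenyl]-3-(TBDPSO)propan-1-ol
Conditions: LaCl3·2LiCl, THF, −78 °C; then aq. NH4Cl
Reagents that add atoms: none
Why: The same Felkin–Anh-controlled Grignard addition as in step 10 should give mainly the anti alcohol. The carbinol configuration is not decisive here because the next step passes through the benzylic cation.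

Step 20
Reactants: 27 (1R,2R)-1-[4-(benzyloxy)-3-methoxyphenyl]-2-[5-bromo-3-methoxy-2-(methoxymethoxy)phenyl]-3-(TBDPSO)propan-1-ol
Product: 29 (2S,3R)-2-[4-(benzyloxy)-3-methoxyphenyl]-5-bromo-7-methoxy-3-[(TBDPSO)methyl]-2,3-dihydro-1-benzofuran, via phenol 28 (not isolated)
Conditions: TsOH·H2O (20 mol %), MeOH/CH2Cl2, 40 °C
Reagents that add atoms: none
Why: Acid methanolysis removes the acetal; the p-alkoxybenzylic alcohol ionises under the same conditions and the freed ortho phenol captures the cation in a five-membered ring closure. The closure is reversible, and the trans ring, with aryl and silyloxymethyl groups on opposite faces, should be the kinetic and the thermodynamic product, while C3 is untouched.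

Step 21
Reactants: 30 (R)-epichlorohydrin; 31 diethyl malonate
Product: 35 ethyl (1S,5R)-2-oxo-3-oxabicyclo[3.1.0]hexane-1-carboxylate, via chlorohydrin 32 (not isolated), via epoxide 33 (not isolated), via cyclopropylmethanol 34 (not isolated)
Conditions: NaOEt, EtOH, 0 °C → reflux
Reagents that add atoms: none
Why: The malonate anion opens the epoxide at its terminal carbon, the alkoxide closes a new epoxide by displacing chloride, and a second deprotonation opens that epoxide at the stereocentre with inversion (3-exo-tet) to the cyclopropane, whose hydroxymethyl group lactonises onto the cis ester. The stereocentre of 30 becomes C5 of 35, the future Cβ.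

Step 22
Reactants: 29 (2S,3R)-2-[4-(benzyloxy)-3-methoxyphenyl]-5-bromo-7-methoxy-3-[(TBDPSO)methyl]-2,3-dihydro-1-benzofuran; 35 ethyl (1S,5R)-2-oxo-3-oxabicyclo[3.1.0]hexane-1-carboxylate
Product: 38 ethyl (4R)-4-{[(2S,3R)-2-[4-(benzyloxy)-3-methoxyphenyl]-7-methoxy-3-[(TBDPSO)methyl]-2,3-dihydro-1-benzofuran-5-yl]methyl}-2-oxooxolane-3-carboxylate (C3 epimers), via aryllithium 36 (not isolated), via arylmagnesium bromide 37 (not isolated)
Conditions: t-BuLi (2.05 equiv), THF, −78 °C; MgBr2·OEt2, −78 → −30 °C; CuI (10 mol %), then 35, −30 → 0 °C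
Reagents that add atoms: none
Why: After bromine–lithium exchange and transmetalation, copper-catalysed homoconjugate addition puts the aryl group on the unsubstituted cyclopropane carbon, and the bond to the doubly activated carbon breaks to a malonate-type enolate. C5 of 35 is not involved and becomes Cβ (R); the labile C3 centre is removed in the next step.

Step 23
Reactants: 38 ethyl (4R)-4-{[(2S,3R)-2-[4-(benzyloxy)-3-methoxyphenyl]-7-methoxy-3-[(TBDPSO)methyl]-2,3-dihydro-1-benzofuran-5-yl]methyl}-2-oxooxolane-3-carboxylate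
Product: 39 (4R)-4-{[(2S,3R)-2-[4-(benzyloxy)-3-methoxyphenyl]-7-methoxy-3-[(TBDPSO)methyl]-2,3-dihydro-1-benzofuran-5-yl]methyl}oxolan-2-one
Conditions: LiCl, DMSO/H2O, 140 °C
Reagents that add atoms: none
Why: Krapcho dealkoxycarbonylation: chloride dealkylates the activated ester, the carboxylate loses CO2 and the lactone enolate is protonated. The medium is near neutral and Cβ is not touched.

Step 24
Reactants: 39 (4R)-4-{[(2S,3R)-2-[4-(benzyloxy)-3-methoxyphenyl]-7-methoxy-3-[(TBDPSO)methyl]-2,3-dihydro-1-benzofuran-5-yl]methyl}oxolan-2-one; 20 2-(benzyloxy)-5-(bromomethyl)-1-[(1S,2S)-1-[4-(benzyloxy)-3-methoxyphenyl]-1,3-bis(TBSO)propan-2-yl]-3-methoxybenzene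
Product: 41 (3R,4R)-3-({4-(benzyloxy)-3-[(1S,2S)-1-[4-(benzyloxy)-3-methoxyphenyl]-1,3-bis(TBSO)propan-2-yl]-5-methoxyphenyl}methyl)-4-{[(2S,3R)-2-[4-(benzyloxy)-3-methoxyphenyl]-7-methoxy-3-[(TBDPSO)methyl]-2,3-dihydro-1-benzofuran-5-yl]methyl}oxolan-2-one, via lithium enolate 40 (not isolated)
Conditions: LiN(SiMe3)2, THF, −78 °C; then 20, DMPU, −78 → −30 °C
Reagents that add atoms: none
Why: Alkylation of the lithium enolate of a β-substituted γ-butyrolactone: the benzylic bromide approaches anti to the β-arylmethyl group, which should set Cα as R and give the trans lactone, the more stable arrangement as well.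

Step 25
Reactants: 41 (3R,4R)-3-({4-(benzyloxy)-3-[(1S,2S)-1-[4-(benzyloxy)-3-methoxyphenyl]-1,3-bis(TBSO)propan-2-yl]-5-methoxyphenyl}methyl)-4-{[(2S,3R)-2-[4-(benzyloxy)-3-methoxyphenyl]-7-methoxy-3-[(TBDPSO)methyl]-2,3-dihydro-1-benzofuran-5-yl]methyl}oxolan-2-one
Product: 42 (3R,4R)-3-({4-(benzyloxy)-3-[(1S,2S)-1-[4-(benzyloxy)-3-methoxyphenyl]-1,3-dihydroxypropan-2-yl]-5-methoxyphenyl}methyl)-4-{[(2S,3R)-2-[4-(benzyloxy)-3-methoxyphenyl]-3-(hydroxymethyl)-7-methoxy-2,3-dihydro-1-benzofuran-5-yl]methyl}oxolan-2-one
Conditions: Bu4NF, AcOH, THF, 0 °C → rt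
Reagents that add atoms: none
Why: Fluoride cleaves all three silyl ethers, and acetic acid buffers the medium so that the lactone and the benzylic carbinol meet no strong base. The phenols are still benzylated, so C7–OH cannot be trapped by the ring B oxygen.

Step 26
Reactants: 42 (3R,4R)-3-({4-(benzyloxy)-3-[(1S,2S)-1-[4-(benzyloxy)-3-methoxyphenyl]-1,3-dihydroxypropan-2-yl]-5-methoxyphenyl}methyl)-4-{[(2S,3R)-2-[4-(benzyloxy)-3-methoxyphenyl]-3-(hydroxymethyl)-7-methoxy-2,3-dihydro-1-benzofuran-5-yl]methyl}oxolan-2-one
Product: 43 (3R,4R)-3-({4-hydroxy-3-[(1S,2S)-1,3-dihydroxy-1-(4-hydroxy-3-methoxyphenyl)propan-2-yl]-5-methoxyphenyl}methyl)-4-{[(2S,3R)-2-(4-hydroxy-3-methoxyphenyl)-3-(hydroxymethyl)-7-methoxy-2,3-dihydro-1-benzofuran-5-yl]methyl}oxolan-2-one (CNP0186558.2)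
Conditions: H2 (1 atm), Pd/C (10 %), EtOAc/EtOH, rt
Reagents that add atoms: none
Why: Hydrogenolysis of the three aryl benzyl ethers, which under neutral conditions at 1 atm are cleaved much faster than the benzylic C7–OH bond or the C2–O bond of the coumaran. The reaction is stopped as soon as debenzylation is complete, and no acid is present.

## Compound list

1 | 4-bromo-2-methoxyphenol | COc1cc(Br)ccc1O | starting material
2 | ethyl (S)-lactate | CCOC(=O)[C@H](C)O | starting material
3 | ethyl (2R)-2-(4-bromo-2-methoxyphenoxy)propanoate | CCOC(=O)[C@@H](C)Oc1ccc(Br)cc1OC | intermediate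
4 | (2R)-2-(4-bromo-2-methoxyphenoxy)propanal | C[C@@H](Oc1ccc(Br)cc1OC)C=O | intermediate (not isolated)
5 | ethyl (2E,4R)-4-(4-bromo-2-methoxyphenoxy)pent-2-enoate | CCOC(=O)/C=C/[C@@H](C)Oc1ccc(Br)cc1OC | intermediate
6 | (2E,4R)-4-(4-bromo-2-methoxyphenoxy)pent-2-en-1-ol | C[C@@H](Oc1ccc(Br)cc1OC)/C=C/CO | intermediate
7 | (2E,4R)-4-(4-bromo-2-methoxyphenoxy)-1-(TBSO)pent-2-ene | C[C@@H](Oc1ccc(Br)cc1OC)/C=C/CO[Si](C)(C)C(C)(C)C | intermediate
8 | (6S)-4-bromo-6-[(2S,3E)-1-(TBSO)pent-3-en-2-yl]-2-methoxycyclohexa-2,4-dien-1-one | C/C=C/[C@H](CO[Si](C)(C)C(C)(C)C)[C@H]1C=C(Br)C=C(OC)C1=O | intermediate (not isolated)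
9 | 4-bromo-2-[(2S,3E)-1-(TBSO)pent-3-en-2-yl]-6-methoxyphenol | C/C=C/[C@H](CO[Si](C)(C)C(C)(C)C)c1cc(Br)cc(OC)c1O | intermediate
10 | 2-(benzyloxy)-5-bromo-1-[(2S,3E)-1-(TBSO)pent-3-en-2-yl]-3-methoxybenzene | C/C=C/[C@H](CO[Si](C)(C)C(C)(C)C)c1cc(Br)cc(OC)c1OCc1ccccc1 | intermediate
11 | 3-{(1S)-1-[2-(benzyloxy)-5-bromo-3-methoxyphenyl]-2-(TBSO)ethyl}-5-methyl-1,2,4-trioxolane (ring carbons as a mixture) | CC1OOC(O1)[C@H](CO[Si](C)(C)C(C)(C)C)c1cc(Br)cc(OC)c1OCc1ccccc1 | intermediate (not isolated)
12 | (2S)-2-[2-(benzyloxy)-5-bromo-3-methoxyphenyl]-3-(TBSO)propanal | O=C[C@H](CO[Si](C)(C)C(C)(C)C)c1cc(Br)cc(OC)c1OCc1ccccc1 | intermediate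
13 | 1-(benzyloxy)-4-bromo-2-methoxybenzene | COc1cc(Br)ccc1OCc1ccccc1 | intermediate
14 | [4-(benzyloxy)-3-methoxyphenyl]magnesium bromide (THF solution) | COc1cc([Mg]Br)ccc1OCc1ccccc1 | intermediate
15 | (1S,2S)-1-[4-(benzyloxy)-3-methoxyphenyl]-2-[2-(benzyloxy)-5-bromo-3-methoxyphenyl]-3-(TBSO)propan-1-ol | COc1cc([C@@H](O)[C@H](CO[Si](C)(C)C(C)(C)C)c2cc(Br)cc(OC)c2OCc2ccccc2)ccc1OCc1ccccc1 | intermediate
16 | (1S,2S)-1-[4-(benzyloxy)-3-methoxyphenyl]-2-[2-(benzyloxy)-5-bromo-3-methoxyphenyl]-1,3-bis(TBSO)propane | COc1cc([C@@H](O[Si](C)(C)C(C)(C)C)[C@H](CO[Si](C)(C)C(C)(C)C)c2cc(Br)cc(OC)c2OCc2ccccc2)ccc1OCc1ccccc1 | intermediate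
17 | {4-(benzyloxy)-3-[(1S,2S)-1-[4-(benzyloxy)-3-methoxyphenyl]-1,3-bis(TBSO)propan-2-yl]-5-methoxyphenyl}lithium | COc1cc([C@@H](O[Si](C)(C)C(C)(C)C)[C@H](CO[Si](C)(C)C(C)(C)C)c2cc([Li])cc(OC)c2OCc2ccccc2)ccc1OCc1ccccc1 | intermediate (not isolated)
18 | 4-(benzyloxy)-3-[(1S,2S)-1-[4-(benzyloxy)-3-methoxyphenyl]-1,3-bis(TBSO)propan-2-yl]-5-methoxybenzaldehyde | COc1cc([C@@H](O[Si](C)(C)C(C)(C)C)[C@H](CO[Si](C)(C)C(C)(C)C)c2cc(C=O)cc(OC)c2OCc2ccccc2)ccc1OCc1ccccc1 | intermediate (not isolated)
19 | {4-(benzyloxy)-3-[(1S,2S)-1-[4-(benzyloxy)-3-methoxyphenyl]-1,3-bis(TBSO)propan-2-yl]-5-methoxyphenyl}methanol | COc1cc([C@@H](O[Si](C)(C)C(C)(C)C)[C@H](CO[Si](C)(C)C(C)(C)C)c2cc(CO)cc(OC)c2OCc2ccccc2)ccc1OCc1ccccc1 | intermediate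
20 | 2-(benzyloxy)-5-(bromomethyl)-1-[(1S,2S)-1-[4-(benzyloxy)-3-methoxyphenyl]-1,3-bis(TBSO)propan-2-yl]-3-methoxybenzene | COc1cc([C@@H](O[Si](C)(C)C(C)(C)C)[C@H](CO[Si](C)(C)C(C)(C)C)c2cc(CBr)cc(OC)c2OCc2ccccc2)ccc1OCc1ccccc1 | intermediate
21 | 5-bromo-1-[(2S,3E)-1-(TBSO)pent-3-en-2-yl]-3-methoxy-2-(methoxymethoxy)benzene | C/C=C/[C@H](CO[Si](C)(C)C(C)(C)C)c1cc(Br)cc(OC)c1OCOC | intermediate
22 | 3-{(1S)-1-[5-bromo-3-methoxy-2-(methoxymethoxy)phenyl]-2-(TBSO)ethyl}-5-methyl-1,2,4-trioxolane (ring carbons as a mixture) | CC1OOC(O1)[C@H](CO[Si](C)(C)C(C)(C)C)c1cc(Br)cc(OC)c1OCOC | intermediate (not isolated)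
23 | (2R)-2-[5-bromo-3-methoxy-2-(methoxymethoxy)phenyl]-3-(TBSO)propan-1-ol | OC[C@H](CO[Si](C)(C)C(C)(C)C)c1cc(Br)cc(OC)c1OCOC | intermediate
24 | (2S)-2-[5-bromo-3-methoxy-2-(methoxymethoxy)phenyl]-1-(TBSO)-3-(TBDPSO)propane | CC(C)(C)[Si](OC[C@H](CO[Si](C)(C)C(C)(C)C)c1cc(Br)cc(OC)c1OCOC)(c1ccccc1)c1ccccc1 | intermediate
25 | (2S)-2-[5-bromo-3-methoxy-2-(methoxymethoxy)phenyl]-3-(TBDPSO)propan-1-ol | CC(C)(C)[Si](OC[C@H](CO)c1cc(Br)cc(OC)c1OCOC)(c1ccccc1)c1ccccc1 | intermediate
26 | (2R)-2-[5-bromo-3-methoxy-2-(methoxymethoxy)phenyl]-3-(TBDPSO)propanal | CC(C)(C)[Si](OC[C@H](C=O)c1cc(Br)cc(OC)c1OCOC)(c1ccccc1)c1ccccc1 | intermediate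
27 | (1R,2R)-1-[4-(benzyloxy)-3-methoxyphenyl]-2-[5-bromo-3-methoxy-2-(methoxymethoxy)phenyl]-3-(TBDPSO)propan-1-ol | COc1cc([C@H](O)[C@@H](CO[Si](c2ccccc2)(c2ccccc2)C(C)(C)C)c2cc(Br)cc(OC)c2OCOC)ccc1OCc1ccccc1 | intermediate
28 | 4-bromo-2-[(1R,2R)-1-[4-(benzyloxy)-3-methoxyphenyl]-1-hydroxy-3-(TBDPSO)propan-2-yl]-6-methoxyphenol | COc1cc([C@H](O)[C@@H](CO[Si](c2ccccc2)(c2ccccc2)C(C)(C)C)c2cc(Br)cc(OC)c2O)ccc1OCc1ccccc1 | intermediate (not isolated)
29 | (2S,3R)-2-[4-(benzyloxy)-3-methoxyphenyl]-5-bromo-7-methoxy-3-[(TBDPSO)methyl]-2,3-dihydro-1-benzofuran | Brc1cc(OC)c2c(c1)[C@H](CO[Si](c1ccccc1)(c1ccccc1)C(C)(C)C)[C@@H](c1ccc(OCc3ccccc3)c(OC)c1)O2 | intermediate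
30 | (R)-epichlorohydrin | ClC[C@H]1CO1 | starting material
31 | diethyl malonate | CCOC(=O)CC(=O)OCC | starting material
32 | diethyl 2-[(2R)-3-chloro-2-hydroxypropyl]propanedioate (as sodium alkoxide) | CCOC(=O)C(C[C@@H](O)CCl)C(=O)OCC | intermediate (not isolated)
33 | diethyl 2-{[(2R)-oxiran-2-yl]methyl}propanedioate | CCOC(=O)C(C[C@@H]1CO1)C(=O)OCC | intermediate (not isolated)
34 | diethyl (2R)-2-(hydroxymethyl)cyclopropane-1,1-dicarboxylate (as sodium alkoxide) | CCOC(=O)C1(C[C@H]1CO)C(=O)OCC | intermediate (not isolated)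
35 | ethyl (1S,5R)-2-oxo-3-oxabicyclo[3.1.0]hexane-1-carboxylate | O=C1OC[C@@H]2C[C@]12C(=O)OCC | intermediate
36 | {(2S,3R)-2-[4-(benzyloxy)-3-methoxyphenyl]-7-methoxy-3-[(TBDPSO)methyl]-2,3-dihydro-1-benzofuran-5-yl}lithium | [Li]c1cc(OC)c2c(c1)[C@H](CO[Si](c1ccccc1)(c1ccccc1)C(C)(C)C)[C@@H](c1ccc(OCc3ccccc3)c(OC)c1)O2 | intermediate (not isolated)
37 | {(2S,3R)-2-[4-(benzyloxy)-3-methoxyphenyl]-7-methoxy-3-[(TBDPSO)methyl]-2,3-dihydro-1-benzofuran-5-yl}magnesium bromide | Br[Mg]c1cc(OC)c2c(c1)[C@H](CO[Si](c1ccccc1)(c1ccccc1)C(C)(C)C)[C@@H](c1ccc(OCc3ccccc3)c(OC)c1)O2 | intermediate (not isolated)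
38 | ethyl (4R)-4-{[(2S,3R)-2-[4-(benzyloxy)-3-methoxyphenyl]-7-methoxy-3-[(TBDPSO)methyl]-2,3-dihydro-1-benzofuran-5-yl]methyl}-2-oxooxolane-3-carboxylate (C3 epimers) | CCOC(=O)C1C(=O)OC[C@@H]1Cc1cc(OC)c2c(c1)[C@H](CO[Si](c1ccccc1)(c1ccccc1)C(C)(C)C)[C@@H](c1ccc(OCc3ccccc3)c(OC)c1)O2 | intermediate
39 | (4R)-4-{[(2S,3R)-2-[4-(benzyloxy)-3-methoxyphenyl]-7-methoxy-3-[(TBDPSO)methyl]-2,3-dihydro-1-benzofuran-5-yl]methyl}oxolan-2-one | O=C1OC[C@@H](C1)Cc1cc(OC)c2c(c1)[C@H](CO[Si](c1ccccc1)(c1ccccc1)C(C)(C)C)[C@@H](c1ccc(OCc3ccccc3)c(OC)c1)O2 | intermediate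
40 | lithium enolate of 39 (lithium (3R)-3-(arylmethyl)-2,3-dihydrofuran-5-olate) | [Li]OC1=C[C@@H](Cc2cc(OC)c3c(c2)[C@H](CO[Si](c2ccccc2)(c2ccccc2)C(C)(C)C)[C@@H](c2ccc(OCc4ccccc4)c(OC)c2)O3)CO1 | intermediate (not isolated)
41 | (3R,4R)-3-({4-(benzyloxy)-3-[(1S,2S)-1-[4-(benzyloxy)-3-methoxyphenyl]-1,3-bis(TBSO)propan-2-yl]-5-methoxyphenyl}methyl)-4-{[(2S,3R)-2-[4-(benzyloxy)-3-methoxyphenyl]-7-methoxy-3-[(TBDPSO)methyl]-2,3-dihydro-1-benzofuran-5-yl]methyl}oxolan-2-one | COc1cc([C@@H](O[Si](C)(C)C(C)(C)C)[C@H](CO[Si](C)(C)C(C)(C)C)c2cc(C[C@H]3C(=O)OC[C@@H]3Cc3cc(OC)c4c(c3)[C@H](CO[Si](c3ccccc3)(c3ccccc3)C(C)(C)C)[C@@H](c3ccc(OCc5ccccc5)c(OC)c3)O4)cc(OC)c2OCc2ccccc2)ccc1OCc1ccccc1 | intermediate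
42 | (3R,4R)-3-({4-(benzyloxy)-3-[(1S,2S)-1-[4-(benzyloxy)-3-methoxyphenyl]-1,3-dihydroxypropan-2-yl]-5-methoxyphenyl}methyl)-4-{[(2S,3R)-2-[4-(benzyloxy)-3-methoxyphenyl]-3-(hydroxymethyl)-7-methoxy-2,3-dihydro-1-benzofuran-5-yl]methyl}oxolan-2-one | COc1cc([C@@H](O)[C@H](CO)c2cc(C[C@H]3C(=O)OC[C@@H]3Cc3cc(OC)c4c(c3)[C@H](CO)[C@@H](c3ccc(OCc5ccccc5)c(OC)c3)O4)cc(OC)c2OCc2ccccc2)ccc1OCc1ccccc1 | intermediate
43 | (3R,4R)-3-({4-hydroxy-3-[(1S,2S)-1,3-dihydroxy-1-(4-hydroxy-3-methoxyphenyl)propan-2-yl]-5-methoxyphenyl}methyl)-4-{[(2S,3R)-2-(4-hydroxy-3-methoxyphenyl)-3-(hydroxymethyl)-7-methoxy-2,3-dihydro-1-benzofuran-5-yl]methyl}oxolan-2-one | COc1cc([C@@H](O)[C@H](CO)c2cc(C[C@H]3C(=O)OC[C@@H]3Cc3cc(OC)c4c(c3)[C@H](CO)[C@@H](c3ccc(O)c(OC)c3)O4)cc(OC)c2O)ccc1O | target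

## Step count and least certain steps

Total: 26 steps. Longest linear sequence: 17 steps (steps 1 to 5, 14 to 20 and 22 to 26).

Step 5 (key step). The most likely failure is heterolysis of the allyl–oxygen bond under Lewis-acid activation in competition with the concerted shift. That would leak configuration into C8 and open [1,3] and para pathways. Turnover may also be slow because the bromine lowers the donor strength of the two ether oxygens, and on forcing the product phenol could add to its own propenyl group. Fallback: form the same C8–aryl bond intermolecularly by a copper-mediated anti-SN2′ arylation of an allylic picolinate, which also transfers a carbinol configuration to C8 but by a different mechanism. It sets out from 1. Iodination ortho to the hydroxyl (N-iodosuccinimide) would give 4-bromo-2-iodo-6-methoxyphenol F1, benzylation would give 2-(benzyloxy)-5-bromo-1-iodo-3-methoxybenzene F2, and iodine–magnesium exchange with i-PrMgCl·LiCl, selective for iodine over bromine, would give [2-(benzyloxy)-5-bromo-3-methoxyphenyl]magnesium chloride F3. The MOM series runs in parallel through 5-bromo-1-iodo-3-methoxy-2-(methoxymethoxy)benzene F4 and [5-bromo-3-methoxy-2-(methoxymethoxy)phenyl]magnesium chloride F5. The allylic partner comes from commercial (S)-but-3-yn-2-ol: its dianion (n-BuLi) and paraformaldehyde would give (4S)-pent-2-yne-1,4-diol F6, trans-reduction with NaAlH2(OCH2CH2OMe)2 would give (2E,4S)-pent-2-ene-1,4-diol F7, silylation of the primary hydroxyl would give (2S,3E)-5-(TBSO)pent-3-en-2-ol F8, and esterification with picolinic acid (DCC, DMAP) would give (2S,3E)-5-(TBSO)pent-3-en-2-yl pyridine-2-carboxylate F9. With CuBr·SMe2 in THF the aryl group of F3 should enter at the silyloxymethyl-bearing alkene carbon anti to the picolinate, so the (S,E)-ester leads to the same (S,E) product as the suprafacial shift of the (R,E)-ether. The fallback comes back to the route at 10 and, with F5 in place of F3, at 21.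

Step 10. The most likely failure is poor facial selectivity, if the silyloxymethyl group competes with ring B for the position anti to the nucleophile. The other is loss of the C8 configuration, or β-elimination of silanolate, through α-deprotonation of the very enolisable aldehyde by the basic reagent. Fallback: replace substrate control by catalyst control with a non-basic aryl donor. [4-(Benzyloxy)-3-methoxyphenyl](ethyl)zinc F10, generated from commercial 4-(benzyloxy)-3-methoxyphenylboronic acid and Et2Zn, would be added to 12 in the presence of a chiral β-amino alcohol ligand of the antipode that directs the aryl group to the Re face of the formyl group, matched with the Felkin–Anh preference. It sets out from 12 and comes back at 15.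

Step 20. The most likely failures are partial loss of the TBDPS ether under the acid, elimination from the benzylic cation to a stilbene, and incomplete equilibration to the trans ring. Fallback: separate deprotection from ring closure and close by SN2 instead of SN1. The acetal of 27 (anti epimer, purified) would be cleaved without ionising the carbinol (Me3SiOTf, 2,2′-bipyridyl, MeCN, 0 °C, then H2O) to give 28 as an isolated compound. A Mitsunobu ring closure (PPh3, DIAD, THF) would then displace the activated benzylic hydroxyl by the phenol with inversion, which from the anti alcohol gives the trans ring. It sets out from 27, comes back at 29 and makes no compound outside the list.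

Step 22. The most likely failures are incomplete halogen–metal exchange or protonation of the aryl metal, and 1,2-addition to the ester or lactone carbonyl of 35 in competition with attack at the cyclopropane methylene. Fallback: build the β-arm by cross-coupling and set Cβ by asymmetric reduction. Miyaura borylation of 29 (bis(pinacolato)diboron, Pd(dppf)Cl2, KOAc) would give the pinacol boronate F11. Suzuki–Miyaura coupling with 4-(bromomethyl)furan-2(5H)-one, taken as a bought reagent (Pd(PPh3)4, K2CO3), would give the 4-(arylmethyl)butenolide F12. Copper hydride conjugate reduction (CuCl, NaOt-Bu, the p-Tol-BINAP antipode that leads to the R lactone, polymethylhydrosiloxane) would give 39. It sets out from 29 and comes back at 39.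

Step 26. The most likely failure is over-reduction: hydrogenolysis of the free benzylic C7–O bond, or of the benzylic C2–O bond of the coumaran, while the last benzyl ether is being removed. Fallback: reverse the order of the two deprotections, so that C7 still carries its silyl ether during hydrogenolysis. H2 and Pd/C on 41 would give the triphenol tris(silyl ether) F13, and buffered Bu4NF/AcOH would then release the three alcohols. It sets out from 41 and comes back at 43.

## Further compounds

F1 | step 5 | 4-bromo-2-iodo-6-methoxyphenol | COc1cc(Br)cc(I)c1O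
F2 | step 5 | 2-(benzyloxy)-5-bromo-1-iodo-3-methoxybenzene | COc1cc(Br)cc(I)c1OCc1ccccc1
F3 | step 5 | [2-(benzyloxy)-5-bromo-3-methoxyphenyl]magnesium chloride | COc1cc(Br)cc([Mg]Cl)c1OCc1ccccc1
F4 | step 5 | 5-bromo-1-iodo-3-methoxy-2-(methoxymethoxy)benzene | COCOc1c(I)cc(Br)cc1OC
F5 | step 5 | [5-bromo-3-methoxy-2-(methoxymethoxy)phenyl]magnesium chloride | COCOc1c([Mg]Cl)cc(Br)cc1OC
F6 | step 5 | (4S)-pent-2-yne-1,4-diol | C[C@H](O)C#CCO
F7 | step 5 | (2E,4S)-pent-2-ene-1,4-diol | C[C@H](O)/C=C/CO
F8 | step 5 | (2S,3E)-5-(TBSO)pent-3-en-2-ol | C[C@H](O)/C=C/CO[Si](C)(C)C(C)(C)C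
F9 | step 5 | (2S,3E)-5-(TBSO)pent-3-en-2-yl pyridine-2-carboxylate | C[C@H](OC(=O)c1ccccn1)/C=C/CO[Si](C)(C)C(C)(C)C
F10 | step 10 | [4-(benzyloxy)-3-methoxyphenyl](ethyl)zinc | CC[Zn]c1ccc(OCc2ccccc2)c(OC)c1
F0 | step 20 | none | none
F11 | step 22 | 2-{(2S,3R)-2-[4-(benzyloxy)-3-methoxyphenyl]-7-methoxy-3-[(TBDPSO)methyl]-2,3-dihydro-1-benzofuran-5-yl}-4,4,5,5-tetramethyl-1,3,2-dioxaborolane | CC1(C)OB(OC1(C)C)c1cc(OC)c2c(c1)[C@H](CO[Si](c1ccccc1)(c1ccccc1)C(C)(C)C)[C@@H](c1ccc(OCc3ccccc3)c(OC)c1)O2
F12 | step 22 | 4-{[(2S,3R)-2-[4-(benzyloxy)-3-methoxyphenyl]-7-methoxy-3-[(TBDPSO)methyl]-2,3-dihydro-1-benzofuran-5-yl]methyl}furan-2(5H)-one | O=C1OCC(=C1)Cc1cc(OC)c2c(c1)[C@H](CO[Si](c1ccccc1)(c1ccccc1)C(C)(C)C)[C@@H](c1ccc(OCc3ccccc3)c(OC)c1)O2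
F13 | step 26 | (3R,4R)-3-({4-hydroxy-3-[(1S,2S)-1-(4-hydroxy-3-methoxyphenyl)-1,3-bis(TBSO)propan-2-yl]-5-methoxyphenyl}methyl)-4-{[(2S,3R)-2-(4-hydroxy-3-methoxyphenyl)-7-methoxy-3-[(TBDPSO)methyl]-2,3-dihydro-1-benzofuran-5-yl]methyl}oxolan-2-one | COc1cc([C@@H](O[Si](C)(C)C(C)(C)C)[C@H](CO[Si](C)(C)C(C)(C)C)c2cc(C[C@H]3C(=O)OC[C@@H]3Cc3cc(OC)c4c(c3)[C@H](CO[Si](c3ccccc3)(c3ccccc3)C(C)(C)C)[C@@H](c3ccc(O)c(OC)c3)O4)cc(OC)c2O)ccc1O
A1 | alternative 1 | methyl 2-[2-{[4-(benzyloxy)-3-methoxyphenyl]methoxy}-5-bromo-3-methoxyphenyl]-2-diazoacetate | COC(=O)C(=[N+]=[N-])c1cc(Br)cc(OC)c1OCc1ccc(OCc2ccccc2)c(OC)c1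
A2 | alternative 1 | methyl cis-(2S,3R)-2-[4-(benzyloxy)-3-methoxyphenyl]-5-bromo-7-methoxy-2,3-dihydro-1-benzofuran-3-carboxylate | Brc1cc(OC)c2c(c1)[C@@H](C(=O)OC)[C@@H](c1ccc(OCc3ccccc3)c(OC)c1)O2
A3 | alternative 1 | methyl trans-(2S,3S)-2-[4-(benzyloxy)-3-methoxyphenyl]-5-bromo-7-methoxy-2,3-dihydro-1-benzofuran-3-carboxylate | Brc1cc(OC)c2c(c1)[C@H](C(=O)OC)[C@@H](c1ccc(OCc3ccccc3)c(OC)c1)O2
A4 | alternative 2 | (4S)-4-benzyl-3-{[2-(benzyloxy)-5-bromo-3-methoxyphenyl]acetyl}-1,3-oxazolidin-2-one | O=C(Cc1cc(Br)cc(OC)c1OCc1ccccc1)N1[C@@H](Cc2ccccc2)COC1=O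
A5 | alternative 2 | 4-(benzyloxy)-3-methoxybenzaldehyde (O-benzylvanillin) | COc1cc(C=O)ccc1OCc1ccccc1
A6 | alternative 2 | (4S)-4-benzyl-3-[(2R,3S)-3-[4-(benzyloxy)-3-methoxyphenyl]-2-[2-(benzyloxy)-5-bromo-3-methoxyphenyl]-3-hydroxypropanoyl]-1,3-oxazolidin-2-one | COc1cc([C@@H](O)[C@H](C(=O)N2[C@@H](Cc3ccccc3)COC2=O)c2cc(Br)cc(OC)c2OCc2ccccc2)ccc1OCc1ccccc1
A7 | alternative 3 | (5S)-5-[(trityloxy)methyl]oxolan-2-one | O=C1CC[C@@H](COC(c2ccccc2)(c2ccccc2)c2ccccc2)O1
A8 | alternative 3 | (2S,3R)-2-[4-(benzyloxy)-3-methoxyphenyl]-5-(bromomethyl)-7-methoxy-3-[(TBSO)methyl]-2,3-dihydro-1-benzofuran | BrCc1cc(OC)c2c(c1)[C@H](CO[Si](C)(C)C(C)(C)C)[C@@H](c1ccc(OCc3ccccc3)c(OC)c1)O2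
A9 | alternative 3 | (3R,5S)-3-{[(2S,3R)-2-[4-(benzyloxy)-3-methoxyphenyl]-7-methoxy-3-[(TBSO)methyl]-2,3-dihydro-1-benzofuran-5-yl]methyl}-5-[(trityloxy)methyl]oxolan-2-one | O=C1[C@H](Cc2cc(OC)c3c(c2)[C@H](CO[Si](C)(C)C(C)(C)C)[C@@H](c2ccc(OCc4ccccc4)c(OC)c2)O3)C[C@@H](COC(c2ccccc2)(c2ccccc2)c2ccccc2)O1
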